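**Retrosynthetic overview**

- The target is the 8,8'-linked dimer of 5,6,7-trihydroxy-3-(4-hydroxyphenyl)chromen-4-one; it is symmetric and has no stereocentre.
- Feature used: in each half, C4a (which carries the C4 carbonyl) lies between two oxygen-bearing carbons, C8a (ring oxygen O1) and C5 (hydroxyl). If ring C opens at O1–C2 and recloses on the C5 oxygen, the old C6 becomes C8 and a 5,7,8-oxygen pattern becomes 5,6,7.
- Last disconnection: both O1–C2 bonds of the target, back to the 6,6'-linked 5,7,8-trioxygenated dimer, carried as its octamethyl ether (acid-induced ring switch of both pyranones together with global demethylation).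
- The 6,6' bond comes from Ullmann homocoupling of a 6-iodo-5,7,8-trimethoxyisoflavone, made from biochanin A by 7-O-methylation, C8 hydroxylation, 8-O-methylation, C6 iodination and 5-O-methylation.
- Ring order: rings A, B and the original rings C arrive with biochanin A; the biaryl bond is made next; the two pyranone rings of the target are formed last.

Key step: step 7

Assumption: the target SMILES carries no axial descriptor, so the hindered biaryl axis is treated as undefined and is made as the racemate.

Remark: the chelated C5 hydroxyls are methylated before the copper coupling; HI removes these peri ethers first in the key step, so the ring switch is unaffected.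

**Route**

Step 1
Reactants: 1 biochanin A; 2 iodomethane
Product: 3 5-hydroxy-7-methoxy-3-(4-methoxyphenyl)-4H-chromen-4-one
Conditions: MeI (1.1 equiv), K2CO3, acetone, reflux
Reagents that add atoms: iodomethane, CI
Why: Williamson ether synthesis: with one equivalent of MeI the acidic, unchelated C7 phenol is alkylated, whereas the C5 hydroxyl is hydrogen bonded to the C4 carbonyl and should stay free.

Step 2
Reactants: 3 5-hydroxy-7-methoxy-3-(4-methoxyphenyl)-4H-chromen-4-one; 4 potassium persulfate
Product: 6 5,8-dihydroxy-7-methoxy-3-(4-methoxyphenyl)-4H-chromen-4-one, via potassium C8 sulfate 5 (not isolated)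
Conditions: K2S2O8, aq KOH (excess), pyridine, 0 °C to rt; then aq HCl, 90 °C, N2
Reagents that add atoms: potassium persulfate, [K+].[K+].[O-]S(=O)(=O)OOS(=O)(=O)[O-]
Why: Elbs persulfate oxidation: the C5 phenoxide attacks a peroxide oxygen of persulfate through its para carbon C8 to give aryl sulfate 5, which acid hydrolyses at the S–O bond to the 5,8-dihydroxy compound; this is the classical entry to 5,8-dihydroxy flavonoids, and ring B has no free phenol to compete.

Step 3
Reactants: 6 5,8-dihydroxy-7-methoxy-3-(4-methoxyphenyl)-4H-chromen-4-one; 2 iodomethane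
Product: 7 5-hydroxy-7,8-dimethoxy-3-(4-methoxyphenyl)-4H-chromen-4-one
Conditions: MeI (1.05 equiv), K2CO3, acetone, reflux, N2
Reagents that add atoms: iodomethane, CI
Why: Williamson ether synthesis: the new C8 phenol is not chelated and should be methylated by one equivalent of MeI, while the C5 hydroxyl stays tied to the carbonyl.

Step 4
Reactants: 7 5-hydroxy-7,8-dimethoxy-3-(4-methoxyphenyl)-4H-chromen-4-one; 8 N-iodosuccinimide
Product: 9 5-hydroxy-6-iodo-7,8-dimethoxy-3-(4-methoxyphenyl)-4H-chromen-4-one
Conditions: NIS (1.05 equiv), TFA (cat.), MeCN, 0 °C to rt, dark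
Reagents that add atoms: N-iodosuccinimide, O=C1CCC(=O)N1I
Why: Electrophilic aromatic iodination: C6 is the only unsubstituted carbon of ring A and is activated by the ortho C5 hydroxyl, the ortho C7 methoxyl and the para ring oxygen, so it should react well before the mono-methoxylated ring B.

Step 5
Reactants: 9 5-hydroxy-6-iodo-7,8-dimethoxy-3-(4-methoxyphenyl)-4H-chromen-4-one; 2 iodomethane
Product: 10 6-iodo-5,7,8-trimethoxy-3-(4-methoxyphenyl)-4H-chromen-4-one
Conditions: MeI (excess), K2CO3, DMF, 50 °C
Reagents that add atoms: iodomethane, CI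
Why: Williamson ether synthesis under more forcing conditions should overcome the chelation of the C5 hydroxyl; capping this phenol removes the acidic proton and the phenoxide that would cause loss of iodine or C–O coupling on copper.

Step 6
Reactants: 10 6-iodo-5,7,8-trimethoxy-3-(4-methoxyphenyl)-4H-chromen-4-one (two molecules)
Product: 11 6,6'-bi[5,7,8-trimethoxy-3-(4-methoxyphenyl)-4H-chromen-4-one]
Conditions: activated Cu powder (copper bronze), DMF, reflux, N2
Reagents that add atoms: none
Why: Ullmann reductive homocoupling: copper inserts into the C6–I bond and two aryl copper units couple; aryl iodides flanked by two methoxyls, iodinated flavone methyl ethers among them, are classical substrates, and the new axis forms as the racemate.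

Step 7
Reactants: 11 6,6'-bi[5,7,8-trimethoxy-3-(4-methoxyphenyl)-4H-chromen-4-one]
Product: 16 8,8'-bi[5,6,7-trihydroxy-3-(4-hydroxyphenyl)-4H-chromen-4-one] (CNP0254964.0), via C6-C6' linked octaphenol 12 (not isolated), via half-opened ketoenol 13 (not isolated), via C6-C8' linked isomer 14 (not isolated), via half-opened ketoenol 15 (not isolated)
Conditions: 57% aq HI, AcOH, reflux, Ar; reverse-phase chromatography
Reagents that add atoms: none
Why: Iodide cleaves the eight aryl methyl ethers by SN2 attack on the protonated ethers (the peri C5 ethers first) to give octaphenol 12, and protonation of a C4 carbonyl then lets water add at C2 and break the O1–C2 bond, which gives ketoenol 13 whose acyl-bearing carbon (former C4a) stands between two free phenols, the former C5 hydroxyl and the former ring oxygen. After rotation about the aryl–C4 bond the former C5 oxygen adds to the aldehyde carbon (6-exo-trig addition to the C=O, then loss of water) and forms the new O1–C2 bond and the pyranone of one half (14); the same opening and 6-exo-trig reclosure through 15 forms the second O1–C2 bond and the second pyranone of 16. The closest known reaction is the Wessely–Moser rearrangement, which accompanies HI demethylation of 5,7,8-trioxygenated flavones and isoflavones and is also documented for flavone dimers joined through C6 or C8. No stereocentre is created, and the hindered biaryl axis is carried as the racemate. The step needs both halves to reclose on the former C5 oxygen and not on the former ring oxygen; as every stage is reversible this is decided by stability, and the substrate should favour the wanted closure because it creates the contiguous hydrogen-bonded 5,6,7-triol and moves the biaryl carbon from between two hydroxyl-bearing carbons (C5 and C7) to the less crowded position between C7 and the tied-back ring oxygen. Should equilibration stop at a mixture with 12 and 14, reverse-phase chromatography would separate the isomers and the unwanted ones would be returned to the same conditions.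

**Compound list**

1 | biochanin A (5,7-dihydroxy-3-(4-methoxyphenyl)-4H-chromen-4-one) | COc1ccc(-c2coc3cc(O)cc(O)c3c2=O)cc1 | starting material
2 | iodomethane | CI | starting material
3 | 5-hydroxy-7-methoxy-3-(4-methoxyphenyl)-4H-chromen-4-one | COc1ccc(-c2coc3cc(OC)cc(O)c3c2=O)cc1 | intermediate
4 | potassium persulfate | [K+].[K+].[O-]S(=O)(=O)OOS(=O)(=O)[O-] | starting material
5 | potassium 5-hydroxy-7-methoxy-3-(4-methoxyphenyl)-4-oxo-4H-chromen-8-yl sulfate | COc1ccc(-c2coc3c(OS(=O)(=O)[O-])c(OC)cc(O)c3c2=O)cc1.[K+] | intermediate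
6 | 5,8-dihydroxy-7-methoxy-3-(4-methoxyphenyl)-4H-chromen-4-one | COc1ccc(-c2coc3c(O)c(OC)cc(O)c3c2=O)cc1 | intermediate
7 | 5-hydroxy-7,8-dimethoxy-3-(4-methoxyphenyl)-4H-chromen-4-one | COc1ccc(-c2coc3c(OC)c(OC)cc(O)c3c2=O)cc1 | intermediate
8 | N-iodosuccinimide | O=C1CCC(=O)N1I | starting material
9 | 5-hydroxy-6-iodo-7,8-dimethoxy-3-(4-methoxyphenyl)-4H-chromen-4-one | COc1ccc(-c2coc3c(OC)c(OC)c(I)c(O)c3c2=O)cc1 | intermediate
10 | 6-iodo-5,7,8-trimethoxy-3-(4-methoxyphenyl)-4H-chromen-4-one | COc1ccc(-c2coc3c(OC)c(OC)c(I)c(OC)c3c2=O)cc1 | intermediate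
11 | 6,6'-bi[5,7,8-trimethoxy-3-(4-methoxyphenyl)-4H-chromen-4-one], racemic axis | COc1ccc(-c2coc3c(OC)c(OC)c(-c4c(OC)c(OC)c5occ(-c6ccc(OC)cc6)c(=O)c5c4OC)c(OC)c3c2=O)cc1 | intermediate
12 | 6,6'-bi[5,7,8-trihydroxy-3-(4-hydroxyphenyl)-4H-chromen-4-one] | Oc1ccc(-c2coc3c(O)c(O)c(-c4c(O)c(O)c5occ(-c6ccc(O)cc6)c(=O)c5c4O)c(O)c3c2=O)cc1 | intermediate
13 | 5,7,8-trihydroxy-3-(4-hydroxyphenyl)-6-{2,4,5,6-tetrahydroxy-3-[(Z)-3-hydroxy-2-(4-hydroxyphenyl)prop-2-enoyl]phenyl}-4H-chromen-4-one | Oc1ccc(-c2coc3c(O)c(O)c(-c4c(O)c(O)c(O)c(C(=O)/C(c5ccc(O)cc5)=C\O)c4O)c(O)c3c2=O)cc1 | intermediate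
14 | 5,7,8-trihydroxy-3-(4-hydroxyphenyl)-6-[5,6,7-trihydroxy-3-(4-hydroxyphenyl)-4-oxo-4H-chromen-8-yl]-4H-chromen-4-one | Oc1ccc(-c2coc3c(O)c(O)c(-c4c(O)c(O)c(O)c5c(=O)c(-c6ccc(O)cc6)coc45)c(O)c3c2=O)cc1 | intermediate
15 | 5,6,7-trihydroxy-3-(4-hydroxyphenyl)-8-{2,4,5,6-tetrahydroxy-3-[(Z)-3-hydroxy-2-(4-hydroxyphenyl)prop-2-enoyl]phenyl}-4H-chromen-4-one | Oc1ccc(-c2coc3c(-c4c(O)c(O)c(O)c(C(=O)/C(c5ccc(O)cc5)=C\O)c4O)c(O)c(O)c(O)c3c2=O)cc1 | intermediate
16 | 8,8'-bi[5,6,7-trihydroxy-3-(4-hydroxyphenyl)-4H-chromen-4-one] (CNP0254964.0) | O=c1c(-c2ccc(O)cc2)coc2c(-c3c(O)c(O)c(O)c4c(=O)c(-c5ccc(O)cc5)coc34)c(O)c(O)c(O)c12 | target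

**Step count and risks**

Total step count: 7. Longest linear sequence: 7 steps, from biochanin A to the target.

Steps most likely to fail:

1. Step 7. The equilibration may stop with only one half, or neither, reclosed on the former C5 oxygen, and long heating may strip the C2 carbon from the opened ketoenol as formic acid. Fallback: carry out the ring switch on the monomer, where it is established, and make the 8,8' bond afterwards. Setting out from 7, hot aqueous HI in AcOH should demethylate and isomerize it to 5,6,7-trihydroxy-3-(4-hydroxyphenyl)-4H-chromen-4-one F1. Exhaustive methylation (MeI, K2CO3, DMF) should give 5,6,7-trimethoxy-3-(4-methoxyphenyl)-4H-chromen-4-one F2. Iodination at the only free carbon of ring A (NIS, TFA, MeCN) should give 8-iodo-5,6,7-trimethoxy-3-(4-methoxyphenyl)-4H-chromen-4-one F3. Ullmann coupling (Cu powder, DMF, reflux) should give 8,8'-bi[5,6,7-trimethoxy-3-(4-methoxyphenyl)-4H-chromen-4-one] F4. BBr3 in CH2Cl2 (−78 °C to rt), which does not open the pyranone, should then cleave the eight ethers and come back to the route at 16.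

2. Step 2. Attack of the chelated phenoxide on persulfate may be slow, so that opening of the pyranone by alkali and over-oxidation of the hydroquinone product compete. Fallback: introduce the C8 oxygen through a halide. Setting out from 3, methylation of the C5 hydroxyl (MeI, K2CO3, DMF) should give 5,7-dimethoxy-3-(4-methoxyphenyl)-4H-chromen-4-one F5. Iodination at C8, the usual site in 5,7-dimethoxychromones (I2, CF3CO2Ag, CH2Cl2), should give 8-iodo-5,7-dimethoxy-3-(4-methoxyphenyl)-4H-chromen-4-one F6. Miyaura borylation (B2pin2, Pd(dppf)Cl2, KOAc, dioxane, 90 °C) should give 5,7-dimethoxy-3-(4-methoxyphenyl)-8-(4,4,5,5-tetramethyl-1,3,2-dioxaborolan-2-yl)-4H-chromen-4-one F7. Oxidation (KHSO5 as the triple salt 2KHSO5·KHSO4·K2SO4, acetone/water, 0 °C) should give 8-hydroxy-5,7-dimethoxy-3-(4-methoxyphenyl)-4H-chromen-4-one F8. BCl3 (CH2Cl2, −20 °C) should then cleave only the peri C5 methyl ether and come back to the route at 6.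

3. Step 6. Insertion and coupling at a carbon flanked by two methoxyls may be slow, so that reductive loss of iodine outruns biaryl formation. Fallback: replace the reductive homocoupling by a cross-coupling of two differently activated halves. Setting out from 10, half of the material would be converted (B2pin2, Pd(dppf)Cl2, KOAc, DMSO, 80 °C) into 5,7,8-trimethoxy-3-(4-methoxyphenyl)-6-(4,4,5,5-tetramethyl-1,3,2-dioxaborolan-2-yl)-4H-chromen-4-one F9. Suzuki–Miyaura coupling of F9 with the remaining 10 (Pd(OAc)2, SPhos, K3PO4, toluene/water, 100 °C) should then come back to the route at 11.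

**Further compounds**

F1 | step 7 | 5,6,7-trihydroxy-3-(4-hydroxyphenyl)-4H-chromen-4-one | O=c1c(-c2ccc(O)cc2)coc2cc(O)c(O)c(O)c12
F2 | step 7 | 5,6,7-trimethoxy-3-(4-methoxyphenyl)-4H-chromen-4-one | COc1ccc(-c2coc3cc(OC)c(OC)c(OC)c3c2=O)cc1
F3 | step 7 | 8-iodo-5,6,7-trimethoxy-3-(4-methoxyphenyl)-4H-chromen-4-one | COc1ccc(-c2coc3c(I)c(OC)c(OC)c(OC)c3c2=O)cc1
F4 | step 7 | 8,8'-bi[5,6,7-trimethoxy-3-(4-methoxyphenyl)-4H-chromen-4-one] | COc1ccc(-c2coc3c(-c4c(OC)c(OC)c(OC)c5c(=O)c(-c6ccc(OC)cc6)coc45)c(OC)c(OC)c(OC)c3c2=O)cc1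
F5 | step 2 | 5,7-dimethoxy-3-(4-methoxyphenyl)-4H-chromen-4-one | COc1ccc(-c2coc3cc(OC)cc(OC)c3c2=O)cc1
F6 | step 2 | 8-iodo-5,7-dimethoxy-3-(4-methoxyphenyl)-4H-chromen-4-one | COc1ccc(-c2coc3c(I)c(OC)cc(OC)c3c2=O)cc1
F7 | step 2 | 5,7-dimethoxy-3-(4-methoxyphenyl)-8-(4,4,5,5-tetramethyl-1,3,2-dioxaborolan-2-yl)-4H-chromen-4-one | COc1ccc(-c2coc3c(B4OC(C)(C)C(C)(C)O4)c(OC)cc(OC)c3c2=O)cc1
F8 | step 2 | 8-hydroxy-5,7-dimethoxy-3-(4-methoxyphenyl)-4H-chromen-4-one | COc1ccc(-c2coc3c(O)c(OC)cc(OC)c3c2=O)cc1
F9 | step 6 | 5,7,8-trimethoxy-3-(4-methoxyphenyl)-6-(4,4,5,5-tetramethyl-1,3,2-dioxaborolan-2-yl)-4H-chromen-4-one | COc1ccc(-c2coc3c(OC)c(OC)c(B4OC(C)(C)C(C)(C)O4)c(OC)c3c2=O)cc1
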